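**Plan**

1. Numbering: core as 2,7-dioxabicyclo[3.2.1]octan-3-one (C1 acylal CH, O2, C3 lactone C=O, C4 CH2, C5 CH, C6 CH–CO2Me, O7, C8 CH bearing the decalin); decalin atoms are primed (C1′ CHMe, C2′ quaternary, C4a′, C8′=C8a′). Cuts, in order: O7–C1 (acetal), C6–H (carbinol back to the ketone of an α-keto ester), C4–C5 (lactone CH2–CH), C6–CO2Me (carbonylation), C8–C2′ (core–decalin), C1′–C2′ (ring B), C4a′–C4′ (side chain).
2. Enabling feature: C5 sits between C4 and C6. With C6 as the ketone of an α-keto ester, C5 is enolisable, and the aldehyde-level C1 can carry O2 as the bromoacetate of a mixed acylal. The bromoacetate CH2 (C4) then reaches C5 through a six-membered transition state that becomes the lactone ring.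
3. Forward order: cyclohexene ring A, then ring B by carbonyl-ene reaction, then tertiary radical plus butenolide (C8–C2′), then conversion to the acyclic α-keto ester acylal, then the δ-lactone by C4–C5 cycloalkylation, then the oxolane by reduction and acetalisation.
4. Stereochemistry: one carbinol centre from a catalytic CBS reduction is relayed by Claisen rearrangement to C4a′ and by the ene reaction to C1′. The radical addition sets C2′ (substrate control) and C8 (anti to the menthyloxy group of the purchased butenolide, which later leaves as menthol). C5 follows C8 (trans), C6 follows C5 (Felkin–Anh), and C1 is fixed by the bridge.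

Key step: step 12

Remark: the acylal carbon of 19, 20 and 21 forms as both epimers and is drawn without configuration; both converge in step 13, where this carbon is re-set by the bridge.
Remark: (1-methoxyethyl)triphenylphosphonium chloride (step 6) is prepared from PPh3 and 1-chloroethyl methyl ether if it is not bought.
Abbreviations in names: Men = (1S,2R,5S)-5-methyl-2-(propan-2-yl)cyclohexyl; Dec = (1S,2R,4aS)-1,2,5,5-tetramethyl-1,2,3,4,4a,5,6,7-octahydronaphthalen-2-yl.

Step 1
Reactants: 1 3-methylcyclohex-2-en-1-one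
Product: 3 3,3-dimethylcyclohex-1-en-1-yl trifluoromethanesulfonate, via lithium enolate 2 (not isolated)
Conditions: Me2CuLi (from MeLi and CuI), Et2O, 0 °C; then PhNTf2, THF, 0 °C to rt
Reagents that add atoms: lithium dimethylcuprate ([Li+].C[Cu-]C); N-phenylbis(trifluoromethanesulfonimide) (O=S(=O)(N(c1ccccc1)S(=O)(=O)C(F)(F)F)C(F)(F)F)
Why: Conjugate addition of the cuprate creates the gem-dimethyl carbon and a regiodefined enolate, and O-sulfonylation of that enolate (conjugate addition–enolate trapping) places the enol triflate double bond next to the quaternary carbon; no stereocenter is formed.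

Step 2
Reactants: 3 3,3-dimethylcyclohex-1-en-1-yl trifluoromethanesulfonate
Product: 5 1-(3,3-dimethylcyclohex-1-en-1-yl)ethan-1-one, via butoxydiene 4 (not isolated)
Conditions: butyl vinyl ether, Pd(OAc)2 (3 mol %), dppp, Et3N, DMF, 80 °C; then 1 M HCl, rt
Reagents that add atoms: butyl vinyl ether (C=COCCCC); water (O)
Why: Heck reaction of the enol triflate with an electron-rich vinyl ether under bidentate-phosphine conditions should couple at the internal vinyl carbon, and hydrolysis of the dienyl ether gives the methyl ketone; no stereocenter is formed.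

Step 3
Reactants: 5 1-(3,3-dimethylcyclohex-1-en-1-yl)ethan-1-one
Product: 6 (1R)-1-(3,3-dimethylcyclohex-1-en-1-yl)ethan-1-ol
Conditions: (S)-2-methyl-CBS-oxazaborolidine (10 mol %), BH3·SMe2, THF, −20 °C
Reagents that add atoms: none
Why: Corey–Bakshi–Shibata reduction, in which the oxazaborolidine differentiates the alkenyl (large) from the methyl (small) group as for aryl methyl ketones, should give the (R)-carbinol, the only decalin stereocenter set by a catalyst.

Step 4
Reactants: 6 (1R)-1-(3,3-dimethylcyclohex-1-en-1-yl)ethan-1-ol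
Product: 8 ethyl 2-[(1S,2E)-2-ethylidene-6,6-dimethylcyclohexyl]acetate, via ketene acetal 7 (not isolated)
Conditions: MeC(OEt)3, EtCO2H (cat.), xylene, 140 °C, ethanol distilled off
Reagents that add atoms: triethyl orthoacetate (CCOC(C)(OCC)OCC)
Why: Johnson–Claisen rearrangement through a chair transition state with the carbinol methyl equatorial should give the (E)-ethylidene group and transfer the carbinol configuration suprafacially to the ring carbon next to the gem-dimethyl group (the future C4a′).

Step 5
Reactants: 8 ethyl 2-[(1S,2E)-2-ethylidene-6,6-dimethylcyclohexyl]acetate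
Product: 9 2-[(1S,2E)-2-ethylidene-6,6-dimethylcyclohexyl]acetaldehyde
Conditions: i-Bu2AlH (1.1 equiv), CH2Cl2, −78 °C; aqueous potassium sodium tartrate
Reagents that add atoms: none
Why: Partial reduction of the ester at low temperature stops at the aldehyde through the tetrahedral aluminium hemiacetal (i-Bu2AlH reduction); the stereocenter and the alkene are untouched.

Step 6
Reactants: 9 2-[(1S,2E)-2-ethylidene-6,6-dimethylcyclohexyl]acetaldehyde
Product: 11 4-[(1S,2E)-2-ethylidene-6,6-dimethylcyclohexyl]butan-2-one, via enol ether 10 (not isolated)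
Conditions: (1-methoxyethyl)triphenylphosphonium chloride, KOtBu, THF, −40 to 0 °C; then 1 M HCl/THF, 0 °C
Reagents that add atoms: (1-methoxyethyl)triphenylphosphonium chloride (COC(C)[P+](c1ccccc1)(c1ccccc1)c1ccccc1.[Cl-]); water (O)
Why: Wittig reaction with the α-methoxyethylidene ylide and mild hydrolysis of the enol ether homologate the aldehyde to the methyl ketone without touching the stereocenter or the ethylidene group.

Step 7
Reactants: 11 4-[(1S,2E)-2-ethylidene-6,6-dimethylcyclohexyl]butan-2-one
Product: 12 (1R,2S,4aS)-1,2,5,5-tetramethyl-1,2,3,4,4a,5,6,7-octahydronaphthalen-2-ol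
Conditions: Me2AlCl (1.5 equiv), CH2Cl2, −78 to 0 °C
Reagents that add atoms: none
Why: Lewis-acid-promoted intramolecular carbonyl-ene reaction: with the side chain axial on ring A the ketone reaches one face of the (E)-ethylidene group only, the chair-like transition state puts the former ethylidene methyl equatorial so that H-1 ends cis to H-4a, and the only allylic hydrogen on that face is on the ring CH2, which gives the 8,8a-alkene; the C2 carbinol configuration is of no consequence because this carbon becomes a radical.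

Step 8
Reactants: 12 (1R,2S,4aS)-1,2,5,5-tetramethyl-1,2,3,4,4a,5,6,7-octahydronaphthalen-2-ol
Product: 14 cesium (1R,2S,4aS)-1,2,5,5-tetramethyl-1,2,3,4,4a,5,6,7-octahydronaphthalen-2-yl oxalate, via methyl oxalate 13 (not isolated)
Conditions: ClC(O)CO2Me, Et3N, DMAP, CH2Cl2, 0 °C; then CsOH (1.0 equiv), THF/H2O, rt
Reagents that add atoms: methyl chlorooxoacetate (COC(=O)C(=O)Cl); cesium hydroxide ([Cs+].[OH-])
Why: Acylation of the tertiary alcohol and saponification of the unhindered methyl ester with one equivalent of CsOH should give the stable cesium alkyl oxalate, a standard precursor of tertiary radicals.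

Step 9
Reactants: 14 cesium oxalate of 12; 15 (5S)-5-(Men-oxy)furan-2(5H)-one
Product: 16 (4R,5S)-5-(Men-oxy)-4-Dec-oxolan-2-one
Conditions: Ir[dF(CF3)ppy]2(dtbbpy)PF6 (1 mol %), H2O (10 equiv), DME/DMF 3:1, blue LEDs, 60 °C
Reagents that add atoms: none
Why: Photoredox oxidation of the oxalate and loss of two CO2 give the tertiary C2′ radical, which adds to the alkoxybutenolide (Giese addition, a known coupling of tertiary alkyl oxalates with such acceptors) anti to the menthyloxy group, setting the future C8, and is expected to bond from the equatorial direction of ring B so that the new chain is equatorial and the C2′ methyl axial, cis to the C1′ methyl.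

Step 10
Reactants: 16 (4R,5S)-5-(Men-oxy)-4-Dec-oxolan-2-one
Product: 18 methyl (4R,5S)-5-(Men-oxy)-4-Dec-4,5-dihydrofuran-2-carboxylate, via ketene acetal phosphate 17 (not isolated)
Conditions: KN(SiMe3)2, (PhO)2P(O)Cl, HMPA, THF, −78 °C; then Pd(PPh3)4 (10 mol %), CO (1 atm), MeOH, Et3N, DMF, 50 °C
Reagents that add atoms: carbon monoxide ([C-]#[O+]); methanol (CO)
Why: O-Phosphorylation of the lactone enolate and palladium-catalysed methoxycarbonylation of the cyclic ketene acetal phosphate (a known coupling of lactone-derived enol phosphates) turn the lactone carbonyl carbon into the enol ether carbon of a 2-alkoxyacrylate, a masked α-keto ester; the stereocenters are untouched.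

Step 11
Reactants: 18 methyl (4R,5S)-5-(Men-oxy)-4-Dec-4,5-dihydrofuran-2-carboxylate
Product: 19 methyl (4R)-5-[(bromoacetyl)oxy]-5-(Men-oxy)-2-oxo-4-Dec-pentanoate
Conditions: BrCH2CO2H (3 equiv), PPTS (5 mol %), 4 Å molecular sieves, CH2Cl2, 0 °C to rt
Reagents that add atoms: bromoacetic acid (OC(=O)CBr)
Why: Proposed new method: the acetal carbon of 18 carries two leaving groups, menthol and the enol of an α-keto ester; the ring oxygen is the poorer donor (its lone pair is delocalised into the acrylate) and the better nucleofuge, so acid should cleave the endocyclic C–O bond to a menthyloxy-stabilised acyclic oxocarbenium ion that bromoacetate captures, while ketonisation of the released enol makes the exchange irreversible; the closest known reaction types are the acid-catalysed addition of carboxylic acids to enol ethers and the transacetalisation of aryloxy acetals, and no selectivity is needed at the acylal carbon because both epimers are used.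

Step 12
Reactants: 19 methyl (4R)-5-[(bromoacetyl)oxy]-5-(Men-oxy)-2-oxo-4-Dec-pentanoate
Product: 20 methyl 2-[(4R,5R)-6-(Men-oxy)-2-oxo-5-Dec-oxan-4-yl]-2-oxoacetate
Conditions: Cs2CO3 (1.5 equiv), Bu4NI (10 mol %), MeCN, 0.01 M, 0 °C to rt
Reagents that add atoms: none
Why: Cs2CO3 deprotonates the CH2 between the ketone and the stereocenter (the only position of 19 acidified by the 1,2-dicarbonyl unit), and the cesium enolate displaces bromide from the bromoacetate carbon in an intramolecular SN2 reaction. The closest known reaction type is the cycloalkylation of ketone and 1,2-dicarbonyl enolates with tethered α-halo esters. The δ-lactone ring closes by 6-exo-tet attack, the new bond being C4–C5 of the final bicycle, while O2, C3 and C1 come in with the acylal tether. The new stereocenter C5 is controlled by the adjacent C8: in the chair-like transition state the decalin is equatorial and the bromoacetate carbon approaches the enolate face anti to it, and because C5 stays enolisable the same trans arrangement is also reached by equilibration, from either acylal epimer. The step needs C-alkylation over O-alkylation and acyl transfer, and intramolecular over intermolecular reaction: O-alkylation would need an eight-membered ring, the soft stabilised enolate prefers the sp3 carbon of the bromoacetate to its ester carbonyl, and high dilution suppresses bimolecular alkylation.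

Step 13
Reactants: 20 methyl 2-[(4R,5R)-6-(Men-oxy)-2-oxo-5-Dec-oxan-4-yl]-2-oxoacetate
Product: 22 methyl (1S,5R,6R,8R)-3-oxo-8-Dec-2,7-dioxabicyclo[3.2.1]octane-6-carboxylate, via hydroxy ester 21 (not isolated)
Conditions: LiAlH(OtBu)3 (1.2 equiv), THF, −78 °C, AcOH quench; crude in CH2Cl2, CSA (20 mol %), 0 °C to rt
Reagents that add atoms: none
Why: Hydride addition to the ketone should follow the Felkin–Anh model (the ring carbon bearing the decalin anti to the hydride, which passes the hydrogen of the α-stereocenter) to give the (R)-carbinol, and acid then lets this hydroxyl displace menthol at the acylal carbon (transacetalisation, five-membered ring closure), the bridge fixing the configuration of C1.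

**Compound list**

1 | 3-methylcyclohex-2-en-1-one | CC1=CC(=O)CCC1 | starting material
2 | lithium 3,3-dimethylcyclohex-1-en-1-olate | [Li+].[O-]C1=CC(C)(C)CCC1 | intermediate
3 | 3,3-dimethylcyclohex-1-en-1-yl trifluoromethanesulfonate | CC1(C)CCCC(OS(=O)(=O)C(F)(F)F)=C1 | intermediate
4 | 1-(1-butoxyethenyl)-3,3-dimethylcyclohex-1-ene | C=C(OCCCC)C1=CC(C)(C)CCC1 | intermediate
5 | 1-(3,3-dimethylcyclohex-1-en-1-yl)ethan-1-one | CC(=O)C1=CC(C)(C)CCC1 | intermediate
6 | (1R)-1-(3,3-dimethylcyclohex-1-en-1-yl)ethan-1-ol | C[C@@H](O)C1=CC(C)(C)CCC1 | intermediate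
7 | 1-[(1R)-1-(1-ethoxyethenyloxy)ethyl]-3,3-dimethylcyclohex-1-ene | C=C(OCC)O[C@H](C)C1=CC(C)(C)CCC1 | intermediate
8 | ethyl 2-[(1S,2E)-2-ethylidene-6,6-dimethylcyclohexyl]acetate | CCOC(=O)C[C@@H]1/C(=C/C)CCCC1(C)C | intermediate
9 | 2-[(1S,2E)-2-ethylidene-6,6-dimethylcyclohexyl]acetaldehyde | O=CC[C@@H]1/C(=C/C)CCCC1(C)C | intermediate
10 | (1S,2E)-2-ethylidene-1-(3-methoxybut-2-en-1-yl)-6,6-dimethylcyclohexane (enol ether E/Z mixture) | COC(C)=CC[C@@H]1/C(=C/C)CCCC1(C)C | intermediate
11 | 4-[(1S,2E)-2-ethylidene-6,6-dimethylcyclohexyl]butan-2-one | CC(=O)CC[C@@H]1/C(=C/C)CCCC1(C)C | intermediate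
12 | (1R,2S,4aS)-1,2,5,5-tetramethyl-1,2,3,4,4a,5,6,7-octahydronaphthalen-2-ol | C[C@]1(O)CC[C@@H]2C(=CCCC2(C)C)[C@H]1C | intermediate
13 | methyl (1R,2S,4aS)-1,2,5,5-tetramethyl-1,2,3,4,4a,5,6,7-octahydronaphthalen-2-yl oxalate | COC(=O)C(=O)O[C@@]1(C)CC[C@@H]2C(=CCCC2(C)C)[C@H]1C | intermediate
14 | cesium (1R,2S,4aS)-1,2,5,5-tetramethyl-1,2,3,4,4a,5,6,7-octahydronaphthalen-2-yl oxalate | [Cs+].[O-]C(=O)C(=O)O[C@@]1(C)CC[C@@H]2C(=CCCC2(C)C)[C@H]1C | intermediate
15 | (5S)-5-{[(1S,2R,5S)-5-methyl-2-(propan-2-yl)cyclohexyl]oxy}furan-2(5H)-one | O=C1C=C[C@@H](O[C@H]2C[C@@H](C)CC[C@@H]2C(C)C)O1 | starting material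
16 | (4R,5S)-5-(Men-oxy)-4-Dec-oxolan-2-one | O=C1C[C@H]([C@]2(C)CC[C@@H]3C(=CCCC3(C)C)[C@H]2C)[C@@H](O[C@H]2C[C@@H](C)CC[C@@H]2C(C)C)O1 | intermediate
17 | (2S,3R)-2-(Men-oxy)-3-Dec-2,3-dihydrofuran-5-yl diphenyl phosphate | O=P(Oc1ccccc1)(Oc1ccccc1)OC1=C[C@H]([C@]2(C)CC[C@@H]3C(=CCCC3(C)C)[C@H]2C)[C@@H](O[C@H]2C[C@@H](C)CC[C@@H]2C(C)C)O1 | intermediate
18 | methyl (4R,5S)-5-(Men-oxy)-4-Dec-4,5-dihydrofuran-2-carboxylate | COC(=O)C1=C[C@H]([C@]2(C)CC[C@@H]3C(=CCCC3(C)C)[C@H]2C)[C@@H](O[C@H]2C[C@@H](C)CC[C@@H]2C(C)C)O1 | intermediate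
19 | methyl (4R)-5-[(bromoacetyl)oxy]-5-(Men-oxy)-2-oxo-4-Dec-pentanoate (both C5 epimers) | COC(=O)C(=O)C[C@H]([C@]1(C)CC[C@@H]2C(=CCCC2(C)C)[C@H]1C)C(O[C@H]1C[C@@H](C)CC[C@@H]1C(C)C)OC(=O)CBr | intermediate
20 | methyl 2-[(4R,5R)-6-(Men-oxy)-2-oxo-5-Dec-oxan-4-yl]-2-oxoacetate (both C6 epimers) | COC(=O)C(=O)[C@@H]1CC(=O)OC(O[C@H]2C[C@@H](C)CC[C@@H]2C(C)C)[C@H]1[C@]1(C)CC[C@@H]2C(=CCCC2(C)C)[C@H]1C | intermediate
21 | methyl (2R)-2-hydroxy-2-[(4R,5R)-6-(Men-oxy)-2-oxo-5-Dec-oxan-4-yl]acetate (both C6 epimers) | COC(=O)[C@H](O)[C@@H]1CC(=O)OC(O[C@H]2C[C@@H](C)CC[C@@H]2C(C)C)[C@H]1[C@]1(C)CC[C@@H]2C(=CCCC2(C)C)[C@H]1C | intermediate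
22 | methyl (1S,5R,6R,8R)-3-oxo-8-[(1S,2R,4aS)-1,2,5,5-tetramethyl-1,2,3,4,4a,5,6,7-octahydronaphthalen-2-yl]-2,7-dioxabicyclo[3.2.1]octane-6-carboxylate | COC(=O)[C@@H]1O[C@H]2OC(=O)C[C@@H]1[C@@H]2[C@]1(C)CC[C@@H]2C(=CCCC2(C)C)[C@H]1C | target

**Step count and risks**

Total steps: 13. Longest linear sequence: 13 (1 to 22); 15 enters as a purchased compound.

Steps most likely to fail:

1. Step 11 (Proposed new method). The process at risk is ionisation at the exocyclic C–O bond with loss of menthol and aromatisation to the furan, or epimerisation next to the oxocarbenium ion, instead of endocyclic cleavage. The fallback uses known reactions, sets out from 18 and returns at 19. Aqueous acid hydrolysis of the enol ether acetal (AcOH/H2O/THF) gives methyl (4R)-4-formyl-2-oxo-4-Dec-butanoate F1. Addition of bromoacetyl bromide to the aldehyde (ZnBr2 cat., CH2Cl2, −20 °C) gives the 1-bromoalkyl bromoacetate F2. Silver-promoted substitution of its acetal bromide with (1S,2R,5S)-menthol (AgOTf, 2,6-di-tert-butyl-4-methylpyridine, CH2Cl2, −40 °C; Koenigs–Knorr type) gives 19.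

2. Step 9. The process at risk is addition of the intermediate alkoxycarbonyl radical, which is axial and homoallylic, to the C8′=C8a′ double bond before the second decarboxylation; incomplete facial selectivity at the quaternary carbon is a second concern. The fallback sets out from 12 and returns at 16, and generates the radical by deoxygenation without an alkoxycarbonyl radical. Condensation of 12 with 5,7-di-tert-butyl-3-phenylbenzoxazolium tetrafluoroborate (pyridine, MTBE, rt) gives the 2-alkoxybenzoxazoline F3, used without isolation. Photoredox oxidation (Ir(ppy)2(dtbbpy)PF6, Bu4NOBz, DMSO, blue LEDs) then triggers β-scission of the C–O bond, and the tertiary radical adds to 15 as in step 9.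

3. Step 13. The process at risk is poor facial selectivity in the hydride addition, or attack of the new alkoxide or hydroxyl on the δ-lactone carbonyl (translactonisation with loss of the acylal). The fallback sets out from 20 and returns at 22. Catalyst-controlled reduction with catecholborane and the enantiomer of 2-methyl-CBS-oxazaborolidine that matches the Felkin–Anh sense (toluene, −78 °C) avoids a free alkoxide. Silylation in the same flask (TESOTf, 2,6-lutidine) gives the triethylsilyl ether F4, which is isolated. HF·pyridine in THF then removes the silyl group under acidic conditions, in which the hydroxyl closes onto the acylal carbon to give 22.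

Further compounds
F1 | step 11 | methyl (4R)-4-formyl-2-oxo-4-[(1S,2R,4aS)-1,2,5,5-tetramethyl-1,2,3,4,4a,5,6,7-octahydronaphthalen-2-yl]butanoate | COC(=O)C(=O)C[C@H]([C@]1(C)CC[C@@H]2C(=CCCC2(C)C)[C@H]1C)C=O
F2 | step 11 | methyl (4R)-5-bromo-5-[(bromoacetyl)oxy]-2-oxo-4-[(1S,2R,4aS)-1,2,5,5-tetramethyl-1,2,3,4,4a,5,6,7-octahydronaphthalen-2-yl]pentanoate (both C5 epimers) | COC(=O)C(=O)C[C@H]([C@]1(C)CC[C@@H]2C(=CCCC2(C)C)[C@H]1C)C(Br)OC(=O)CBr
F3 | step 9 | 5,7-di-tert-butyl-3-phenyl-2-{[(1R,2S,4aS)-1,2,5,5-tetramethyl-1,2,3,4,4a,5,6,7-octahydronaphthalen-2-yl]oxy}-2,3-dihydro-1,3-benzoxazole | CC(C)(C)c1cc(C(C)(C)C)c2OC(O[C@@]3(C)CC[C@@H]4C(=CCCC4(C)C)[C@H]3C)N(c3ccccc3)c2c1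
F4 | step 13 | methyl (2R)-2-[(triethylsilyl)oxy]-2-[(4R,5R)-6-(Men-oxy)-2-oxo-5-Dec-oxan-4-yl]acetate (both C6 epimers) | COC(=O)[C@H](O[Si](CC)(CC)CC)[C@@H]1CC(=O)OC(O[C@H]2C[C@@H](C)CC[C@@H]2C(C)C)[C@H]1[C@]1(C)CC[C@@H]2C(=CCCC2(C)C)[C@H]1C
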